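**Plan**
1. Retrosynthesis: the three O–Si bonds are cut first. Ring A (C4a, C5, C6, C7, C8, C8a) is then opened at C5–C6, C7–C8 and C4a–C5, with C8–C8a traced back to a 1,2-shift. This leads to a 2-(diazoacetyl)-4-pyranone and a chiral siloxyalkyne.
2. Enabling feature: ring A is a phloroglucinol ring whose only carbon substituent (C6) lies between the C5 and C7 oxygens and which shares C4a=C8a with ring C. A ketene carbon can therefore supply C5–O, the two ynol ether carbons C6 and C7–O, a diazomethyl carbon C8, and the C2=C3 bond of a 4-pyranone C8a and C4a.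
3. The diazo ketone is cut at its diazomethyl–carbonyl bond and at the C3–C1' aryl bond, back to kojic acid. The alkyne is cut at its C–O bond and at C1''–C2'' of the side chain, back to methacrolein.
4. Forward: ring C comes from kojic acid, ring B is attached by Suzuki–Miyaura coupling, the side chain enters with the alkyne, ring A is closed last on the pyranone, and fluoride then frees the three hydroxyls.
5. Stereochemistry: the one stereocentre, (R) at C2'', is set by chiral phosphoric acid-catalysed allenylboration of methacrolein and carried through as a silyl ether.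

Key step: step 9

Assumption: the (R)-configured phosphoric acid is taken to direct Re-face allenylboration of methacrolein as it does with aryl and alkenyl aldehydes; if a Mosher ester analysis showed the opposite sense, the (S)-acid would be used.

**Route**

Step 1
Reactants: 1 kojic acid (5-hydroxy-2-(hydroxymethyl)-4H-pyran-4-one)
Product: 2 6-(hydroxymethyl)-4-oxo-4H-pyran-3-yl trifluoromethanesulfonate
Conditions: PhNTf2, Et3N, DMF, 0 °C to rt
Reagents that add atoms: N-phenylbis(trifluoromethanesulfonimide), O=S(=O)(N(c1ccccc1)S(=O)(=O)C(F)(F)F)C(F)(F)F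
Why: Et3N ionizes only the acidic enolic 5-hydroxyl, and the mild triflyl donor PhNTf2 sulfonylates that oxyanion while leaving the neutral primary alcohol alone (chemoselective O-triflation).

Step 2
Reactants: 3 4-(4,4,5,5-tetramethyl-1,3,2-dioxaborolan-2-yl)phenol
Product: 4 triisopropyl[4-(4,4,5,5-tetramethyl-1,3,2-dioxaborolan-2-yl)phenoxy]silane
Conditions: TIPSCl, imidazole, DMF, rt
Reagents that add atoms: triisopropylsilyl chloride, CC(C)[Si](Cl)(C(C)C)C(C)C
Why: Imidazole-promoted silylation of a phenol, to which the pinacol boronate is inert; the bulky aryl silyl ether should survive the aqueous base, oxidation and acid chloride chemistry that follow.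

Step 3
Reactants: 2 6-(hydroxymethyl)-4-oxo-4H-pyran-3-yl trifluoromethanesulfonate; 4 triisopropyl[4-(4,4,5,5-tetramethyl-1,3,2-dioxaborolan-2-yl)phenoxy]silane
Product: 5 2-(hydroxymethyl)-5-[4-(triisopropylsilyloxy)phenyl]-4H-pyran-4-one
Conditions: Pd(PPh3)4 (5 mol %), K2CO3, 1,4-dioxane/H2O (10:1), 80 °C
Reagents that add atoms: none
Why: Suzuki–Miyaura coupling, in which zerovalent palladium inserts readily into the C–O bond of the electron-poor α-triflyloxy enone and the carbonate-activated boronate delivers the aryl group to form the C3–C1' bond, with the free alcohol and the aryl silyl ether as spectators.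

Step 4
Reactants: 5 2-(hydroxymethyl)-5-[4-(triisopropylsilyloxy)phenyl]-4H-pyran-4-one
Product: 7 4-oxo-5-[4-(triisopropylsilyloxy)phenyl]-4H-pyran-2-carboxylic acid, via aldehyde 6 (not isolated)
Conditions: TEMPO (cat.), PhI(OAc)2, MeCN/H2O (1:1), rt
Reagents that add atoms: water, O
Why: Oxoammonium oxidation (TEMPO/PhI(OAc)2) in aqueous acetonitrile takes the primary alcohol to the electron-poor aldehyde 6, whose hydrate is oxidized again to the acid, under near-neutral conditions that spare the base-sensitive pyranone and the aryl silyl ether.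

Step 5
Reactants: 7 4-oxo-5-[4-(triisopropylsilyloxy)phenyl]-4H-pyran-2-carboxylic acid
Product: 9 2-(2-diazoacetyl)-5-[4-(triisopropylsilyloxy)phenyl]-4H-pyran-4-one, via acid chloride 8 (not isolated)
Conditions: (COCl)2, DMF (cat.), CH2Cl2, 0 °C to rt; evaporate; CH2N2 (excess), Et2O/THF, 0 °C
Reagents that add atoms: diazomethane, C=[N+]=[N-]; oxalyl chloride, O=C(Cl)C(=O)Cl (chlorine of 8 only)
Why: Acylation of diazomethane by a non-enolizable acid chloride (first stage of the Arndt–Eistert sequence), a reaction in use on chromone-2-carbonyl chlorides; at 0 °C C-acylation should be much faster than dipolar cycloaddition to the pyranone double bond, and the excess diazomethane takes up the HCl.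

Step 6
Reactants: 10 methacrolein; 11 allenylboronic acid pinacol ester (4,4,5,5-tetramethyl-2-(propa-1,2-dien-1-yl)-1,3,2-dioxaborolane)
Product: 13 (3R)-2-methylhex-1-en-5-yn-3-ol, via borate ester 12 (not isolated)
Conditions: (R)-TRIP [(R)-3,3'-bis(2,4,6-triisopropylphenyl)-1,1'-binaphthyl-2,2'-diyl hydrogen phosphate] (5 mol %), 4 Å MS, toluene, −20 to 0 °C; then aq NaHCO3
Reagents that add atoms: none
Why: Chiral phosphoric acid-catalysed allenylboration (propargylation), in which the acid hydrogen-bonds to the boronate in a closed six-membered SE2' transition state, so that only the homopropargylic alcohol forms and the allenyl group is delivered to the Re face of the aldehyde, which sets the (R) centre.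

Step 7
Reactants: 13 (3R)-2-methylhex-1-en-5-yn-3-ol
Product: 14 tert-butyldimethyl{[(3R)-2-methylhex-1-en-5-yn-3-yl]oxy}silane
Conditions: TBSCl, imidazole, DMF, rt
Reagents that add atoms: tert-butyldimethylsilyl chloride, CC(C)(C)[Si](C)(C)Cl
Why: Imidazole-promoted silylation of a secondary alcohol; the silyl ether masks the hydroxyl through the organolithium chemistry and the benzannulation and is removed by fluoride at the end.

Step 8
Reactants: 14 tert-butyldimethyl{[(3R)-2-methylhex-1-en-5-yn-3-yl]oxy}silane
Product: 17 tert-butyldimethyl{[(3R)-2-methyl-6-(triisopropylsilyloxy)hex-1-en-5-yn-3-yl]oxy}silane, via lithium acetylide 15 (not isolated), via lithium ynolate 16 (not isolated)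
Conditions: n-BuLi, THF, −78 °C; then LiOOt-Bu [from t-BuOOH and LiN(SiMe3)2, THF, −78 °C], −78 to 0 °C; then TIPSOTf, −78 to 0 °C
Reagents that add atoms: lithium tert-butyl peroxide, [Li+].CC(C)(C)O[O-] (oxygen atom); triisopropylsilyl trifluoromethanesulfonate, CC(C)[Si](OS(=O)(=O)C(F)(F)F)(C(C)C)C(C)C; n-butyllithium, [Li]CCCC (lithium of 15 and 16 only)
Why: Oxidation of a lithium acetylide by lithium tert-butyl peroxide (attack of the acetylide on the O–O bond) gives the lithium ynolate, which the hard, bulky silyl triflate captures on oxygen to give the siloxyalkyne; the silyl ether and the isolated alkene are inert to these reagents.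

Step 9
Reactants: 9 2-(2-diazoacetyl)-5-[4-(triisopropylsilyloxy)phenyl]-4H-pyran-4-one; 17 tert-butyldimethyl{[(3R)-2-methyl-6-(triisopropylsilyloxy)hex-1-en-5-yn-3-yl]oxy}silane
Product: 22 6-[(2R)-2-(tert-butyldimethylsilyloxy)-3-methylbut-3-en-1-yl]-5-hydroxy-7-(triisopropylsilyloxy)-3-[4-(triisopropylsilyloxy)phenyl]-4H-chromen-4-one, via pyranonylketene 18 (not isolated), via cyclobutenone 19 (not isolated), via dienylketene 20 (not isolated), via cyclohexadienone 21 (not isolated)
Conditions: 17 (1.2 equiv), hν (365 nm), ClCH2CH2Cl, 25 °C; then 80 °C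
Reagents that add atoms: none
Why: Irradiation at 365 nm should excite the diazo ketone in preference to the aryl pyranone, and Wolff rearrangement (1,2-shift of the pyranonyl carbon, which makes C8–C8a) gives ketene 18, which adds to siloxyalkyne 17 in a polarity-matched [2+2] cycloaddition (chain-bearing alkyne carbon to the ketene carbonyl carbon) to form C5–C6 and C7–C8 in cyclobutenone 19. Reversible 4π-electrocyclic opening of 19, under light or on warming to 80 °C, gives dienylketene 20, and ring A closes by thermal disrotatory 6π-electrocyclization of the ketene carbon (C5) onto pyranone C3 (C4a), after which dienone 21 tautomerizes to the C5 phenol. The closest known reaction type is the Danheiser benzannulation in its diazo ketone variant with siloxyalkynes, established for alkenyl, aryl and heteroaryl diazomethyl ketones; here the C2=C3 bond of the 4-pyranone takes the part of the vinyl group. No lasting stereocentre is created (the sp3 carbons of 19 and 21 are lost on aromatization), and the (R)-silyloxy centre lies outside the reacting array and meets neither acid nor base. The step needs regioselectivity in the [2+2] event, which the donor oxygen of the ynol ether secures so that the chain ends at C6 between the C5 and C7 oxygens, and a single mode of ring closure, which is certain because the ketene-bearing pyranone carbon has only one ring carbon neighbour, the other being O1. Capture of the ketene by the product should be slow because the new C5 hydroxyl is hydrogen-bonded to the C4 carbonyl.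

Step 10
Reactants: 22 6-[(2R)-2-(tert-butyldimethylsilyloxy)-3-methylbut-3-en-1-yl]-5-hydroxy-7-(triisopropylsilyloxy)-3-[4-(triisopropylsilyloxy)phenyl]-4H-chromen-4-one
Product: 23 5,7-dihydroxy-6-[(2R)-2-hydroxy-3-methylbut-3-en-1-yl]-3-(4-hydroxyphenyl)-4H-chromen-4-one
Conditions: Bu4NF, AcOH, THF, 0 °C to rt
Reagents that add atoms: none
Why: Fluoride cleaves the two aryl silyl ethers and the secondary silyl ether through Si–F bond formation, and the acetic acid buffer keeps the medium mild enough to avoid base-induced opening of the chromone and acid-induced cyclization of the allylic alcohol onto the neighbouring phenols.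

**Compound list**

1 | kojic acid, 5-hydroxy-2-(hydroxymethyl)-4H-pyran-4-one | OCc1cc(=O)c(O)co1 | starting material
2 | 6-(hydroxymethyl)-4-oxo-4H-pyran-3-yl trifluoromethanesulfonate | OCc1cc(=O)c(OS(=O)(=O)C(F)(F)F)co1 | intermediate
3 | 4-(4,4,5,5-tetramethyl-1,3,2-dioxaborolan-2-yl)phenol | CC1(C)OB(c2ccc(O)cc2)OC1(C)C | starting material
4 | triisopropyl[4-(4,4,5,5-tetramethyl-1,3,2-dioxaborolan-2-yl)phenoxy]silane | CC(C)[Si](Oc1ccc(B2OC(C)(C)C(C)(C)O2)cc1)(C(C)C)C(C)C | intermediate
5 | 2-(hydroxymethyl)-5-[4-(triisopropylsilyloxy)phenyl]-4H-pyran-4-one | OCc1cc(=O)c(-c2ccc(O[Si](C(C)C)(C(C)C)C(C)C)cc2)co1 | intermediate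
6 | 4-oxo-5-[4-(triisopropylsilyloxy)phenyl]-4H-pyran-2-carbaldehyde (not isolated) | O=Cc1cc(=O)c(-c2ccc(O[Si](C(C)C)(C(C)C)C(C)C)cc2)co1 | intermediate
7 | 4-oxo-5-[4-(triisopropylsilyloxy)phenyl]-4H-pyran-2-carboxylic acid | OC(=O)c1cc(=O)c(-c2ccc(O[Si](C(C)C)(C(C)C)C(C)C)cc2)co1 | intermediate
8 | 4-oxo-5-[4-(triisopropylsilyloxy)phenyl]-4H-pyran-2-carbonyl chloride (not isolated) | O=C(Cl)c1cc(=O)c(-c2ccc(O[Si](C(C)C)(C(C)C)C(C)C)cc2)co1 | intermediate
9 | 2-(2-diazoacetyl)-5-[4-(triisopropylsilyloxy)phenyl]-4H-pyran-4-one | [N-]=[N+]=CC(=O)c1cc(=O)c(-c2ccc(O[Si](C(C)C)(C(C)C)C(C)C)cc2)co1 | intermediate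
10 | methacrolein | C=C(C)C=O | starting material
11 | allenylboronic acid pinacol ester | C=C=CB1OC(C)(C)C(C)(C)O1 | starting material
12 | 4,4,5,5-tetramethyl-2-{[(3R)-2-methylhex-1-en-5-yn-3-yl]oxy}-1,3,2-dioxaborolane (not isolated) | C=C(C)[C@H](OB1OC(C)(C)C(C)(C)O1)CC#C | intermediate
13 | (3R)-2-methylhex-1-en-5-yn-3-ol | C=C(C)[C@H](O)CC#C | intermediate
14 | tert-butyldimethyl{[(3R)-2-methylhex-1-en-5-yn-3-yl]oxy}silane | C=C(C)[C@H](O[Si](C)(C)C(C)(C)C)CC#C | intermediate
15 | lithium acetylide of 14 (not isolated) | C=C(C)[C@H](O[Si](C)(C)C(C)(C)C)CC#C[Li] | intermediate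
16 | lithium (4R)-4-(tert-butyldimethylsilyloxy)-5-methylhex-5-en-1-yn-1-olate (not isolated) | C=C(C)[C@H](O[Si](C)(C)C(C)(C)C)CC#CO[Li] | intermediate
17 | tert-butyldimethyl{[(3R)-2-methyl-6-(triisopropylsilyloxy)hex-1-en-5-yn-3-yl]oxy}silane | C=C(C)[C@H](O[Si](C)(C)C(C)(C)C)CC#CO[Si](C(C)C)(C(C)C)C(C)C | intermediate
18 | 2-(2-oxoethenyl)-5-[4-(triisopropylsilyloxy)phenyl]-4H-pyran-4-one, the pyranonylketene (not isolated) | O=C=Cc1cc(=O)c(-c2ccc(O[Si](C(C)C)(C(C)C)C(C)C)cc2)co1 | intermediate
19 | 2-[(2R)-2-(tert-butyldimethylsilyloxy)-3-methylbut-3-en-1-yl]-4-{4-oxo-5-[4-(triisopropylsilyloxy)phenyl]-4H-pyran-2-yl}-3-(triisopropylsilyloxy)cyclobut-2-en-1-one, both configurations at C4 (not isolated) | C=C(C)[C@H](O[Si](C)(C)C(C)(C)C)CC1=C(O[Si](C(C)C)(C(C)C)C(C)C)C(c2cc(=O)c(-c3ccc(O[Si](C(C)C)(C(C)C)C(C)C)cc3)co2)C1=O | intermediate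
20 | (3E)-2-[(2R)-2-(tert-butyldimethylsilyloxy)-3-methylbut-3-en-1-yl]-4-{4-oxo-5-[4-(triisopropylsilyloxy)phenyl]-4H-pyran-2-yl}-3-(triisopropylsilyloxy)buta-1,3-dien-1-one, pyranonyl cis to the ketene carbon (not isolated) | C=C(C)[C@H](O[Si](C)(C)C(C)(C)C)CC(=C=O)/C(O[Si](C(C)C)(C(C)C)C(C)C)=C\c1cc(=O)c(-c2ccc(O[Si](C(C)C)(C(C)C)C(C)C)cc2)co1 | intermediate
21 | 6-[(2R)-2-(tert-butyldimethylsilyloxy)-3-methylbut-3-en-1-yl]-7-(triisopropylsilyloxy)-3-[4-(triisopropylsilyloxy)phenyl]-4aH-chromene-4,5-dione, either configuration at C4a (not isolated) | C=C(C)[C@H](O[Si](C)(C)C(C)(C)C)CC1=C(O[Si](C(C)C)(C(C)C)C(C)C)C=C2OC=C(c3ccc(O[Si](C(C)C)(C(C)C)C(C)C)cc3)C(=O)C2C1=O | intermediate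
22 | 6-[(2R)-2-(tert-butyldimethylsilyloxy)-3-methylbut-3-en-1-yl]-5-hydroxy-7-(triisopropylsilyloxy)-3-[4-(triisopropylsilyloxy)phenyl]-4H-chromen-4-one | C=C(C)[C@H](O[Si](C)(C)C(C)(C)C)Cc1c(O[Si](C(C)C)(C(C)C)C(C)C)cc2occ(-c3ccc(O[Si](C(C)C)(C(C)C)C(C)C)cc3)c(=O)c2c1O | intermediate
23 | 5,7-dihydroxy-6-[(2R)-2-hydroxy-3-methylbut-3-en-1-yl]-3-(4-hydroxyphenyl)-4H-chromen-4-one | C=C(C)[C@H](O)Cc1c(O)cc2occ(-c3ccc(O)cc3)c(=O)c2c1O | target

**Step count**

Total: 10 steps. Longest linear sequence: 6 steps (steps 1, 3, 4, 5, 9, 10, from kojic acid 1 to target 23); the alkyne branch (steps 6, 7, 8) joins at step 9.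

**Steps most likely to fail**

1. Step 9. What may go wrong: the aryl pyranone or the product competes for the light and photoisomerizes, nitrogen loss stays incomplete, or the ketene dimerizes before the alkyne captures it. Fallback: the same ketene is released without light by dehydrochlorination. Setting out from diazo ketone 9, silver-catalysed Arndt–Eistert homologation (PhCO2Ag, Et3N, THF/H2O, rt) should give {4-oxo-5-[4-(triisopropylsilyloxy)phenyl]-4H-pyran-2-yl}acetic acid F1. This acid is handled cold, since a vinylogous β-keto acid of this kind may lose CO2, and is converted at once with (COCl)2 and catalytic DMF into {4-oxo-5-[4-(triisopropylsilyloxy)phenyl]-4H-pyran-2-yl}acetyl chloride F2. Slow addition of Et3N to F2 and siloxyalkyne 17 in toluene at rt releases ketene 18 at low concentration. The route is rejoined at 18 and cyclobutenone 19, which is heated at 80–110 °C in the same pot to give 22.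

2. Step 8. What may go wrong: oxygen transfer from the peroxide to the acetylide stays incomplete, or the ynol silyl ether is hydrolysed during isolation. Fallback: ynolate 16 is built by Kowalski ester homologation instead of acetylide oxidation. Setting out from methacrolein 10, a Mukaiyama aldol addition of 1-ethoxy-1-(trimethylsilyloxy)ethene under Ti(OiPr)4 with a BINOL-derived tridentate Schiff-base ligand and 3,5-di-tert-butylsalicylic acid (ligand enantiomer chosen for Re-face attack) should give ethyl (3R)-4-methyl-3-(trimethylsilyloxy)pent-4-enoate F3. Acidic work-up frees ethyl (3R)-3-hydroxy-4-methylpent-4-enoate F4, and TBSCl/imidazole gives ethyl (3R)-3-(tert-butyldimethylsilyloxy)-4-methylpent-4-enoate F5. Treatment of F5 with CH2Br2 and lithium 2,2,6,6-tetramethylpiperidide (THF, −78 °C) forms lithium (4R)-1,1-dibromo-4-(tert-butyldimethylsilyloxy)-5-methylhexa-1,5-dien-2-olate F6, which on bromine–lithium exchange with n-BuLi (−78 to 0 °C) rearranges to ynolate 16. The route is rejoined at 16, which is silylated with TIPSOTf as in step 8 to give 17, used without chromatography if it proves labile.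

3. Step 6. What may go wrong: facial selectivity is poor with a small, unhindered enal, or the volatile alcohol is lost on isolation. Fallback: racemic propargylation followed by Sharpless kinetic resolution. Setting out from methacrolein 10, Barbier propargylation with propargyl bromide and Zn (THF/aq NH4Cl, 0 °C) should give racemic 2-methylhex-1-en-5-yn-3-ol F7. Epoxidation with Ti(OiPr)4, L-(+)-diisopropyl tartrate and t-BuOOH (4 Å MS, CH2Cl2, −20 °C), run to just past half conversion, is expected to consume the (S)-enantiomer as (1S)-1-[(2R)-2-methyloxiran-2-yl]but-3-yn-1-ol F8 and to leave the (R)-alcohol. The route is rejoined at 13, which can be silylated directly (step 7) to limit losses by evaporation.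

**Further compounds**

F1 | step 9 | {4-oxo-5-[4-(triisopropylsilyloxy)phenyl]-4H-pyran-2-yl}acetic acid | OC(=O)Cc1cc(=O)c(-c2ccc(O[Si](C(C)C)(C(C)C)C(C)C)cc2)co1
F2 | step 9 | {4-oxo-5-[4-(triisopropylsilyloxy)phenyl]-4H-pyran-2-yl}acetyl chloride | O=C(Cl)Cc1cc(=O)c(-c2ccc(O[Si](C(C)C)(C(C)C)C(C)C)cc2)co1
F3 | step 8 | ethyl (3R)-4-methyl-3-(trimethylsilyloxy)pent-4-enoate | C=C(C)[C@H](O[Si](C)(C)C)CC(=O)OCC
F4 | step 8 | ethyl (3R)-3-hydroxy-4-methylpent-4-enoate | C=C(C)[C@H](O)CC(=O)OCC
F5 | step 8 | ethyl (3R)-3-(tert-butyldimethylsilyloxy)-4-methylpent-4-enoate | C=C(C)[C@H](O[Si](C)(C)C(C)(C)C)CC(=O)OCC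
F6 | step 8 | lithium (4R)-1,1-dibromo-4-(tert-butyldimethylsilyloxy)-5-methylhexa-1,5-dien-2-olate | C=C(C)[C@H](O[Si](C)(C)C(C)(C)C)CC(O[Li])=C(Br)Br
F7 | step 6 | racemic 2-methylhex-1-en-5-yn-3-ol | C=C(C)C(O)CC#C
F8 | step 6 | (1S)-1-[(2R)-2-methyloxiran-2-yl]but-3-yn-1-ol | C#CC[C@H](O)[C@@]1(C)CO1
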